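**Retrosynthetic overview**
1. The 1,2-dioxine (the only ring) is formed last: suprafacial [4+2] addition of singlet oxygen to the (3E,5Z)-dienoic acid 17 held in a chiral guanidinium ion pair sets C3 and C6.
2. 17 comes from the key C4–C5 bond formation, a Suzuki–Miyaura sp2–sp2 coupling of (Z)-alkenyl boronate 11 with (E)-bromo acid 16; each partner brings one defined alkene geometry.
3. 11 comes from a Negishi sp3–sp2 coupling of the alkylzinc from iodide 6 with (Z)-bromoalkenyl boronate 9 (bromoboration of but-1-yne); 6 comes from hex-1-ene by two Zr-catalysed carboaluminations that set both side-chain stereocentres.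
4. 16 comes from but-1-yne by anti addition of IBr, site-selective Pd coupling with the zinc enolate of methyl bromoacetate, and saponification.

Assumption: the ring is numbered O1, O2, C3 (CH2CO2H), C4 (Et), C5, C6 (Et, side chain), and the enantiomer of the guanidine director G, trans-4,8-diphenyl-1,5,7-triazabicyclo[4.4.0]dec-5-ene (C1CC(c2ccccc2)N=C3NC(c4ccccc4)CCN13), is the one that leads to the (3R,6R) ring, to be assigned by experiment.

**Step 1**
Reactants: 1 hex-1-ene
Product: 3 (4S)-4-ethyloct-1-ene, via (S)-(2-ethylhexyl)diethylalane 2 (not isolated)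
Conditions: Et3Al (1.5 equiv), (+)-(NMI)2ZrCl2 (5 mol%; the enantiomer that gives 2S products), IBAO, CH2Cl2, 0 °C to rt; then Zn(OTf)2, DMF; CH2=CHBr (excess), PdCl2(DPEphos) (3 mol%), DIBAL-H (6 mol%), rt
Reagents that add atoms: triethylaluminium CC[Al](CC)CC; vinyl bromide C=CBr
Why: Zr-catalysed asymmetric carboalumination (ZACA) delivers ethyl to one face of the terminal alkene and sets C4 as S (about 90% ee); the alane is then vinylated in the same pot by a Zn-promoted Pd-catalysed Negishi-type coupling.

**Step 2**
Reactants: 3 (4S)-4-ethyloct-1-ene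
Product: 5 (2S,4S)-4-ethyl-2-methyloctan-1-ol, via [(2S,4S)-4-ethyl-2-methyloctyl]dimethylalane 4 (not isolated)
Conditions: Me3Al (2 equiv), (+)-(NMI)2ZrCl2 (5 mol%), MAO (20 mol%), CH2Cl2, 0 °C to rt; then O2, 0 °C; 2 M HCl; SiO2 chromatography to remove the C2 epimer
Reagents that add atoms: trimethylaluminium C[Al](C)C; oxygen O=O
Why: A second ZACA reaction (methylalumination) sets C2 as S under catalyst control and O2 oxidises the C–Al bond with retention; removing the minor diastereomer at the alcohol stage also removes most material from the minor enantiomer of 3, so 5 is obtained in high ee.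

**Step 3**
Reactants: 5 (2S,4S)-4-ethyl-2-methyloctan-1-ol
Product: 6 (2S,4S)-4-ethyl-1-iodo-2-methyloctane
Conditions: I2, PPh3, imidazole, CH2Cl2, 0 °C to rt
Reagents that add atoms: iodine II
Why: Appel-type iodination of a primary alcohol; no stereocentre is touched.

**Step 4**
Reactants: 7 but-1-yne
Product: 9 2-[(1Z)-2-bromobut-1-en-1-yl]-4,4,5,5-tetramethyl-1,3,2-dioxaborolane, via (Z)-2-bromobutenyl dibromoborane 8 (not isolated)
Conditions: BBr3 (1.0 equiv), CH2Cl2, −78 °C to rt; then pinacol, rt
Reagents that add atoms: boron tribromide BrB(Br)Br; pinacol CC(C)(O)C(C)(C)O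
Why: syn-Bromoboration of the terminal alkyne (Br to the internal carbon, B to the terminus) fixes the Z geometry, and pinacol turns the dibromoborane into a stable boronate.

**Step 5**
Reactants: 6 (2S,4S)-4-ethyl-1-iodo-2-methyloctane; 9 2-[(1Z)-2-bromobut-1-en-1-yl]-4,4,5,5-tetramethyl-1,3,2-dioxaborolane
Product: 11 2-[(1Z,4S,6S)-2,6-diethyl-4-methyldec-1-en-1-yl]-4,4,5,5-tetramethyl-1,3,2-dioxaborolane, via alkylzinc iodide 10 (not isolated)
Conditions: 6, Zn dust, LiCl, THF, 40 °C; then 9, Pd(t-Bu3P)2 (2 mol%), THF, rt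
Reagents that add atoms: none
Why: Zinc insertion gives the alkylzinc, and Negishi coupling at the C–Br bond proceeds with retention, so the side-chain CH2 ends cis to boron; the boronate is inert because no base is present.

**Step 6**
Reactants: 7 but-1-yne
Product: 12 (1E)-2-bromo-1-iodobut-1-ene
Conditions: IBr (1.05 equiv), CH2Cl2, −78 to 0 °C, dark
Reagents that add atoms: iodine monobromide IBr
Why: Electrophilic anti addition of IBr (iodine to the terminal carbon, bromide to the internal carbon) gives the E-dihaloalkene.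

**Step 7**
Reactants: 12 (1E)-2-bromo-1-iodobut-1-ene; 13 methyl bromoacetate
Product: 15 methyl (3E)-4-bromohex-3-enoate, via Reformatsky reagent 14 (not isolated)
Conditions: 13, Zn dust (TMSCl-activated), THF, 40 °C; then 12, Pd2(dba)3 (2 mol%), XPhos (4 mol%), THF, rt
Reagents that add atoms: none
Why: Reformatsky reagent formation followed by a Pd-catalysed Negishi-type coupling that is selective for the unhindered terminal C–I bond over the internal C–Br bond and retains the alkene geometry.

**Step 8**
Reactants: 15 methyl (3E)-4-bromohex-3-enoate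
Product: 16 (3E)-4-bromohex-3-enoic acid
Conditions: LiOH (1.5 equiv), THF/H2O (3:1), 0 °C; then 1 M HCl
Reagents that add atoms: lithium hydroxide [Li+].[OH-]
Why: Saponification of the methyl ester at 0 °C; the β,γ-alkene and the vinyl bromide are untouched.

**Step 9**
Reactants: 11 2-[(1Z,4S,6S)-2,6-diethyl-4-methyldec-1-en-1-yl]-4,4,5,5-tetramethyl-1,3,2-dioxaborolane; 16 (3E)-4-bromohex-3-enoic acid
Product: 17 (3E,5Z,8S,10S)-4,6,10-triethyl-8-methyltetradeca-3,5-dienoic acid
Conditions: Pd(OAc)2 (3 mol%), SPhos (6 mol%), K3PO4 (3 equiv), THF/H2O (10:1), 40 °C; then 1 M HCl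
Reagents that add atoms: none
Why: Suzuki–Miyaura coupling of two stereodefined alkenyl partners forms the C4–C5 bond with retention at both, giving the (3E,5Z)-diene; the substrate reacts as its carboxylate, which prevents migration of the alkene into conjugation.

**Step 10**
Reactants: 17 (3E,5Z,8S,10S)-4,6,10-triethyl-8-methyltetradeca-3,5-dienoic acid
Product: 20 2-[(3R,6R)-4,6-diethyl-6-[(2S,4S)-4-ethyl-2-methyloctyl]-3,6-dihydro-1,2-dioxin-3-yl]acetic acid, via guanidinium dienoate salt 18 (not isolated), via guanidinium salt of the cyclic peroxide 19 (not isolated)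
Conditions: G (1.05 equiv, enantiomer giving 3R,6R), CH2Cl2, rt; then TPP (0.5 mol%), O2, 590 nm LED, −78 °C; then 0.5 M HCl wash (G recovered)
Reagents that add atoms: oxygen O=O
Why: Proposed new method: chiral-guanidinium-directed [4+2] photooxygenation, in which the carboxylate of 17 is held in a bidentate C2-symmetric guanidinium salt bridge (18) whose 4,8-phenyl groups cover one π-face of the neighbouring C3=C4 terminus, so singlet oxygen adds suprafacially to the open face of the s-cis diene; the (3E,5Z) geometry fixes the relative configuration (CH2CO2H cis to the C6 ethyl) and the director the absolute one (3R,6R); the closest known reaction types are the singlet-oxygen [4+2] cycloaddition of acyclic 1,3-dienes to 3,6-dihydro-1,2-dioxines and auxiliary-shielded or hydrogen-bond-directed photooxygenations of chiral dienes.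

**Compound list**
1 | hex-1-ene | C=CCCCC | starting material
2 | diethyl[(2S)-2-ethylhexyl]alumane | CCCC[C@H](CC)C[Al](CC)CC | intermediate
3 | (4S)-4-ethyloct-1-ene | CCCC[C@H](CC)CC=C | intermediate
4 | [(2S,4S)-4-ethyl-2-methyloctyl]dimethylalumane | CCCC[C@H](CC)C[C@H](C)C[Al](C)C | intermediate
5 | (2S,4S)-4-ethyl-2-methyloctan-1-ol | CCCC[C@H](CC)C[C@H](C)CO | intermediate
6 | (2S,4S)-4-ethyl-1-iodo-2-methyloctane | CCCC[C@H](CC)C[C@H](C)CI | intermediate
7 | but-1-yne | CCC#C | starting material
8 | dibromo[(1Z)-2-bromobut-1-en-1-yl]borane | CC/C(Br)=C/B(Br)Br | intermediate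
9 | 2-[(1Z)-2-bromobut-1-en-1-yl]-4,4,5,5-tetramethyl-1,3,2-dioxaborolane | CC/C(Br)=C/B1OC(C)(C)C(C)(C)O1 | intermediate
10 | [(2S,4S)-4-ethyl-2-methyloctyl](iodo)zinc | CCCC[C@H](CC)C[C@H](C)C[Zn]I | intermediate
11 | 2-[(1Z,4S,6S)-2,6-diethyl-4-methyldec-1-en-1-yl]-4,4,5,5-tetramethyl-1,3,2-dioxaborolane | CCCC[C@H](CC)C[C@H](C)C/C(CC)=C\B1OC(C)(C)C(C)(C)O1 | intermediate
12 | (1E)-2-bromo-1-iodobut-1-ene | CC/C(Br)=C\I | intermediate
13 | methyl bromoacetate | COC(=O)CBr | starting material
14 | bromo(2-methoxy-2-oxoethyl)zinc | COC(=O)C[Zn]Br | intermediate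
15 | methyl (3E)-4-bromohex-3-enoate | CC/C(Br)=C\CC(=O)OC | intermediate
16 | (3E)-4-bromohex-3-enoic acid | CC/C(Br)=C\CC(=O)O | intermediate
17 | (3E,5Z,8S,10S)-4,6,10-triethyl-8-methyltetradeca-3,5-dienoic acid | CCCC[C@H](CC)C[C@H](C)C/C(CC)=C\C(CC)=C\CC(=O)O | intermediate
18 | trans-4,8-diphenyl-1,5,7-triazabicyclo[4.4.0]dec-5-enium (3E,5Z,8S,10S)-4,6,10-triethyl-8-methyltetradeca-3,5-dienoate (the SMILES of G, 18 and 19 omit the stereocentres of the single-enantiomer guanidine) | CCCC[C@H](CC)C[C@H](C)C/C(CC)=C\C(CC)=C\CC(=O)[O-].C1CC(c2ccccc2)[NH+]=C3NC(c4ccccc4)CCN13 | intermediate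
19 | trans-4,8-diphenyl-1,5,7-triazabicyclo[4.4.0]dec-5-enium 2-[(3R,6R)-4,6-diethyl-6-[(2S,4S)-4-ethyl-2-methyloctyl]-3,6-dihydro-1,2-dioxin-3-yl]acetate | CCCC[C@H](CC)C[C@H](C)C[C@]1(CC)C=C(CC)[C@@H](CC(=O)[O-])OO1.C1CC(c2ccccc2)[NH+]=C3NC(c4ccccc4)CCN13 | intermediate
20 | 2-[(3R,6R)-4,6-diethyl-6-[(2S,4S)-4-ethyl-2-methyloctyl]-3,6-dihydro-1,2-dioxin-3-yl]acetic acid | CCCC[C@H](CC)C[C@H](C)C[C@]1(CC)C=C(CC)[C@@H](CC(=O)O)OO1 | target

**Totals**
Total step count: 10. Longest linear sequence: 6 steps (1, 2, 3, 5, 9, 10).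

**Steps most likely to fail, and fallbacks**

Step 10 is the new method and the main risk: the ion pair may give little face selectivity, and ene reactions of singlet oxygen at the allylic positions compete with the cycloaddition. The fallback uses known chemistry and drops reagent control. It sets out from 17, which is photooxygenated without any director (TPP, O2, visible light, CH2Cl2, −78 °C), the standard singlet-oxygen [4+2] cycloaddition. This gives 20 together with about an equal amount of the diastereomer with the opposite ring configuration, 2-[(3S,6S)-4,6-diethyl-6-[(2S,4S)-4-ethyl-2-methyloctyl]-3,6-dihydro-1,2-dioxin-3-yl]acetic acid F3. The two are separated by preparative HPLC on a chiral phase, and the route is rejoined at 20.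

Step 7 is the second risk: the Reformatsky reagent may also attack the C–Br bond, or the β,γ-unsaturated ester may drift into conjugation. The fallback sets out from 12 and builds the acetic acid unit by allylation and oxidative cleavage instead of enolate coupling. Pd-catalysed coupling of 12 with allylzinc bromide at the C–I bond gives (4E)-5-bromohepta-1,4-diene F1. Lemieux–Johnson cleavage of its terminal alkene (cat. OsO4, NaIO4, 2,6-lutidine, dioxane/H2O) gives (3E)-4-bromohex-3-enal F2. Pinnick oxidation (NaClO2, NaH2PO4, 2-methylbut-2-ene) comes back to the route at 16 and bypasses 15.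

Step 5 is the third risk: the (Z)-bromoalkenyl boronate 9 can isomerise, and the β-branched alkylzinc may couple slowly. The fallback sets out from 6 and 7 and replaces the bromoboration–Negishi sequence by a copper-catalysed three-component carboboration (CuCl/Xantphos, B2pin2, NaOt-Bu, THF). Boron adds to the terminal carbon of but-1-yne and the alkyl group of 6 to the internal carbon in a syn sense, which comes back at 11 directly; it makes no compound outside the list (F0).

**Further compounds**
F0 | step 5 | none | none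
F1 | step 7 | (4E)-5-bromohepta-1,4-diene | CC/C(Br)=C\CC=C
F2 | step 7 | (3E)-4-bromohex-3-enal | CC/C(Br)=C\CC=O
F3 | step 10 | 2-[(3S,6S)-4,6-diethyl-6-[(2S,4S)-4-ethyl-2-methyloctyl]-3,6-dihydro-1,2-dioxin-3-yl]acetic acid | CCCC[C@H](CC)C[C@H](C)C[C@@]1(CC)C=C(CC)[C@H](CC(=O)O)OO1
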